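**Plan**
Eudesmane numbering is used throughout, also for the open chain (C1 CHBr, C4 carbinol, C5 ring-fusion CH, C6 CHOAc, C7 CH-iPr, C10 C-Me).
- The first cut is C5–C10, the bond shared by ring A (C1–C5, C10) and ring B (C5–C10), together with C1–Br and C4–O; this leaves a ten-membered (1(10)E,4E)-germacradien-6-yl acetate.
- The feature that allows the key step: C6 is a carbinol carbon between C5 (one end of the C4=C5 alkene masked by the C4 carbinol and C5 methine) and the isopropyl-bearing C7. The second cut, C5–C6, is therefore the addition of an alkenyl metal (C5) to an aldehyde (C6).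
- The chain is then cut at C1–C2 (sp2–sp3 coupling) and at the two C–CH3 bonds on C10 and C4 (carbometalation), leaving a C6–C10/C1 alkyne obtained from (R)-piperitone opened at its double bond.
- Forward: chain assembly (steps 1–10), ten-membered ring by Ni/Cr closure (step 11), then rings A and B together by bromonium-triggered transannular C5–C10 bonding (step 13).
- Stereochemistry: C7 comes from piperitone; both E-alkenes from syn-carboalumination; C6 from 1,2-induction by C7 in the ring closure; C1, C10, C5 and C4 from anti addition across the two E-alkenes in the ring conformer fixed by C6/C7.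

Key step: step 11

Assumption: commercial (R)-piperitone supplies C7; if its optical purity is insufficient, keto acid 3 would be enriched by crystallisation of a salt with a chiral amine before step 2.

**Route**

Step 1
Reactants: 1 (R)-piperitone
Product: 3 (2R)-5-oxo-2-(propan-2-yl)hexanoic acid, via ozonide 2 (not isolated)
Conditions: O3, CH2Cl2, −78 °C; then 30% aq. H2O2, AcOH, 0 °C → rt
Reagents that add atoms: ozone [O-][O+]=O; hydrogen peroxide OO
Why: Ozonolysis of the enone C=C with oxidative work-up is the classical enone → nor-keto acid degradation (the former ring CH leaves as CO2 by oxidative decarboxylation of the α-keto acid), and it runs under non-enolising conditions, so the isopropyl-bearing centre (future C7) should be carried over unchanged.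

Step 2
Reactants: 3 (2R)-5-oxo-2-(propan-2-yl)hexanoic acid
Product: 4 (5R)-6-hydroxy-5-(propan-2-yl)hexan-2-one
Conditions: BH3·SMe2 (1.05 equiv), THF, −15 → 0 °C; then MeOH
Reagents that add atoms: none
Why: Borane reduces a carboxylic acid through its acyloxyborane faster than it reduces a ketone, so one equivalent at low temperature should give the primary alcohol (future C6) chemoselectively without affecting C7.

Step 3
Reactants: 4 (5R)-6-hydroxy-5-(propan-2-yl)hexan-2-one
Product: 5 (5R)-6-{[tert-butyl(dimethyl)silyl]oxy}-5-(propan-2-yl)hexan-2-one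
Conditions: TBSCl, imidazole, CH2Cl2, 0 °C → rt
Reagents that add atoms: tert-butyl(chloro)dimethylsilane CC(C)(C)[Si](C)(C)Cl
Why: Imidazole-promoted silylation of the primary hydroxyl is routine and also draws the hydroxy ketone/lactol equilibrium to the open-chain ketone.

Step 4
Reactants: 5 (5R)-6-{[tert-butyl(dimethyl)silyl]oxy}-5-(propan-2-yl)hexan-2-one
Product: 7 tert-butyl(dimethyl){[(2R)-2-(propan-2-yl)hex-5-yn-1-yl]oxy}silane, via enol phosphate 6 (not isolated)
Conditions: LDA (1.1 equiv), THF, −78 °C; ClP(O)(OEt)2, −78 °C → rt; then LDA (2.3 equiv), −78 °C → rt; H2O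
Reagents that add atoms: none
Why: This is the established methyl ketone → terminal alkyne conversion (kinetic deprotonation at the methyl group, O-phosphorylation, base-induced elimination of diethyl phosphate), and the stereocentre is remote from every acidic site.

Step 5
Reactants: 7 tert-butyl(dimethyl){[(2R)-2-(propan-2-yl)hex-5-yn-1-yl]oxy}silane, 8 trimethylaluminium
Product: 10 tert-butyl{[(2R,5E)-6-iodo-5-methyl-2-(propan-2-yl)hex-5-en-1-yl]oxy}dimethylsilane, via alkenylalane 9 (not isolated)
Conditions: Me3Al (2.5 equiv), Cp2ZrCl2 (0.25 equiv), CH2Cl2, 0 °C → rt; then I2, THF, −30 → 0 °C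
Reagents that add atoms: trimethylaluminium C[Al](C)C; iodine II
Why: Zirconium-catalysed carboalumination adds Me–Al syn across the terminal alkyne with methyl at the internal carbon, and iodinolysis of the C–Al bond goes with retention, which should fix the E geometry of the future C1=C10 alkene and install the C10 methyl.

Step 6
Reactants: 10 tert-butyl{[(2R,5E)-6-iodo-5-methyl-2-(propan-2-yl)hex-5-en-1-yl]oxy}dimethylsilane, 11 (4-bromobut-1-yn-1-yl)trimethylsilane
Product: 13 tert-butyl(dimethyl){[(2R,5E)-5-methyl-2-(propan-2-yl)-10-(trimethylsilyl)dec-5-en-9-yn-1-yl]oxy}silane, via alkylzinc bromide 12 (not isolated)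
Conditions: 11, Zn dust, LiCl, THF, 50 °C; then 10, Pd(PPh3)4 (5 mol %), THF–DMF, rt
Reagents that add atoms: (4-bromobut-1-yn-1-yl)trimethylsilane C[Si](C)(C)C#CCCBr
Why: Negishi sp2–sp3 coupling of an alkenyl iodide with a primary alkylzinc halide proceeds with retention of alkene geometry and brings in C2–C5 as a silyl-masked alkyne.

Step 7
Reactants: 13 tert-butyl(dimethyl){[(2R,5E)-5-methyl-2-(propan-2-yl)-10-(trimethylsilyl)dec-5-en-9-yn-1-yl]oxy}silane
Product: 14 tert-butyl(dimethyl){[(2R,5E)-5-methyl-2-(propan-2-yl)dec-5-en-9-yn-1-yl]oxy}silane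
Conditions: K2CO3, MeOH, rt
Reagents that add atoms: none
Why: Carbonate-catalysed methanolysis cleaves the alkynyl C–Si bond under conditions that leave a primary TBS ether intact.

Step 8
Reactants: 14 tert-butyl(dimethyl){[(2R,5E)-5-methyl-2-(propan-2-yl)dec-5-en-9-yn-1-yl]oxy}silane, 8 trimethylaluminium
Product: 16 tert-butyl{[(2R,5E,9E)-10-iodo-5,9-dimethyl-2-(propan-2-yl)deca-5,9-dien-1-yl]oxy}dimethylsilane, via alkenylalane 15 (not isolated)
Conditions: Me3Al (2.5 equiv), Cp2ZrCl2 (0.25 equiv), CH2Cl2, 0 °C → rt; then I2, THF, −30 → 0 °C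
Reagents that add atoms: trimethylaluminium C[Al](C)C; iodine II
Why: A second zirconium-catalysed syn-carboalumination/iodinolysis, selective for the terminal alkyne over the trisubstituted alkene, should give the (E)-alkenyl iodide at C5 with the C4 methyl in place.

Step 9
Reactants: 16 tert-butyl{[(2R,5E,9E)-10-iodo-5,9-dimethyl-2-(propan-2-yl)deca-5,9-dien-1-yl]oxy}dimethylsilane
Product: 17 (2R,5E,9E)-10-iodo-5,9-dimethyl-2-(propan-2-yl)deca-5,9-dien-1-ol
Conditions: TBAF, THF, 0 °C → rt
Reagents that add atoms: none
Why: Fluoride-induced Si–O cleavage is routine, and the alkenyl iodide and both alkenes are inert to it.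

Step 10
Reactants: 17 (2R,5E,9E)-10-iodo-5,9-dimethyl-2-(propan-2-yl)deca-5,9-dien-1-ol
Product: 18 (2R,5E,9E)-10-iodo-5,9-dimethyl-2-(propan-2-yl)deca-5,9-dienal
Conditions: Dess–Martin periodinane, pyridine, CH2Cl2, 0 °C → rt; used directly
Reagents that add atoms: none
Why: Buffered Dess–Martin oxidation is non-basic and should give the α-branched aldehyde without epimerising C7, provided the aldehyde is taken on at once.

Step 11
Reactants: 18 (2R,5E,9E)-10-iodo-5,9-dimethyl-2-(propan-2-yl)deca-5,9-dienal
Product: 20 (1(10)E,4E,6S,7R)-germacra-1(10),4-dien-6-ol, via alkenylchromium species 19 (not isolated)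
Conditions: CrCl2 (8 equiv), NiCl2 (0.1 equiv), degassed DMSO–THF (3:1), rt, syringe-pump addition of 18 to about 3 mM final concentration; H2O; chromatography on Et3N-deactivated silica below 25 °C
Reagents that add atoms: none
Why: Ni(0), formed from NiCl2 by Cr(II), inserts into the C5–I bond with retention, transmetalation to Cr(III) gives the configurationally stable (E)-alkenylchromium 19, and this carbonyl-selective nucleophile adds to the C6 aldehyde to form C5–C6. The closest known reaction type is the Nozaki–Hiyama–Kishi macrocyclisation of ω-formyl alkenyl iodides to medium-ring allylic alcohols. One ring is closed, the ten-membered carbocycle, in a 10-exo-trig mode (carbonyl oxygen outside the new ring, both E-alkenes inside it). The new stereocentre C6 is controlled by the adjacent C7 centre through 1,2-induction in the Felkin–Anh sense, with isopropyl antiperiplanar to the forming bond and the nucleophile passing H-7, which should give (6S) and hence the 6,7-cis relation of ring B. The step needs this facial selectivity (secured by the α-isopropyl branch), retention of both E geometries (secured by the stereoretentive Ni/Cr sequence) and cyclisation over oligomerisation (secured by slow addition at high dilution and by the two rigid E-trisubstituted alkenes that pre-fold the chain). The neutral, non-basic organochromium should leave the epimerisable C7–H untouched.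

Step 12
Reactants: 20 (1(10)E,4E,6S,7R)-germacra-1(10),4-dien-6-ol, 21 acetic anhydride
Product: 22 (1(10)E,4E,6S,7R)-germacra-1(10),4-dien-6-yl acetate
Conditions: Ac2O, pyridine, DMAP (cat.), CH2Cl2, 0 °C → rt
Reagents that add atoms: acetic anhydride CC(=O)OC(C)=O
Why: DMAP-catalysed acylation of the secondary allylic alcohol is basic throughout, which avoids acid-triggered transannular cyclisation of the diene and retains the C6 configuration.

Step 13
Reactants: 22 (1(10)E,4E,6S,7R)-germacra-1(10),4-dien-6-yl acetate
Product: 24 austradiol acetate [(1R,4R,5S,6S,7R,10R)-1-bromo-4-hydroxyeudesman-6-yl acetate], via acetoxonium ion 23 (not isolated)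
Conditions: NBS (1.05 equiv), acetone–H2O (9:1), 0 °C, dark
Reagents that add atoms: N-bromosuccinimide O=C1CCC(=O)N1Br; water O
Why: This is a bromonium-induced transannular cation–olefin cyclisation of a cyclodeca-1,5-diene with neighbouring-group termination, in which NBS attacks the remote, more electron-rich C1=C10 alkene at C1 from the ring periphery, C5 bonds to C10 in the crossed chair–chair-like conformer that keeps the 6-acetoxy group pseudo-equatorial (H-6 rather than OAc between the C4 and C10 methyl groups), the ester carbonyl captures C4 anti to the new C5–C10 bond as acetoxonium ion 23 and water opens this to the secondary acetate and tertiary alcohol, so that anti addition across both E-alkenes should set 1R, 10R, 5S and 4R (equatorial Br and OH, trans ring fusion) relative to C6 and C7.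

**Compound list**

1 | (R)-piperitone, (6R)-3-methyl-6-(propan-2-yl)cyclohex-2-en-1-one | O=C1[C@@H](C(C)C)CCC(C)=C1 | starting material
2 | ozonide (1,2,4-trioxolane) of 1 across the former C=C, formed in the flask | CC12OOC(O1)C(=O)[C@@H](C(C)C)CC2 | intermediate
3 | (2R)-5-oxo-2-(propan-2-yl)hexanoic acid | CC(=O)CC[C@H](C(C)C)C(=O)O | intermediate
4 | (5R)-6-hydroxy-5-(propan-2-yl)hexan-2-one (in equilibrium with its lactol) | CC(=O)CC[C@H](C(C)C)CO | intermediate
5 | (5R)-6-{[tert-butyl(dimethyl)silyl]oxy}-5-(propan-2-yl)hexan-2-one | CC(=O)CC[C@H](C(C)C)CO[Si](C)(C)C(C)(C)C | intermediate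
6 | (5R)-6-{[tert-butyl(dimethyl)silyl]oxy}-5-(propan-2-yl)hex-1-en-2-yl diethyl phosphate, formed in the flask | C=C(OP(=O)(OCC)OCC)CC[C@H](C(C)C)CO[Si](C)(C)C(C)(C)C | intermediate
7 | tert-butyl(dimethyl){[(2R)-2-(propan-2-yl)hex-5-yn-1-yl]oxy}silane | C#CCC[C@H](C(C)C)CO[Si](C)(C)C(C)(C)C | intermediate
8 | trimethylaluminium | C[Al](C)C | starting material
9 | {(1E,5R)-6-{[tert-butyl(dimethyl)silyl]oxy}-2-methyl-5-(propan-2-yl)hex-1-en-1-yl}dimethylalumane, formed in the flask | C[Al](C)/C=C(C)/CC[C@H](C(C)C)CO[Si](C)(C)C(C)(C)C | intermediate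
10 | tert-butyl{[(2R,5E)-6-iodo-5-methyl-2-(propan-2-yl)hex-5-en-1-yl]oxy}dimethylsilane | I/C=C(C)/CC[C@H](C(C)C)CO[Si](C)(C)C(C)(C)C | intermediate
11 | (4-bromobut-1-yn-1-yl)trimethylsilane | C[Si](C)(C)C#CCCBr | starting material
12 | bromo[4-(trimethylsilyl)but-3-yn-1-yl]zinc, formed in the flask | C[Si](C)(C)C#CCC[Zn]Br | intermediate
13 | tert-butyl(dimethyl){[(2R,5E)-5-methyl-2-(propan-2-yl)-10-(trimethylsilyl)dec-5-en-9-yn-1-yl]oxy}silane | C[Si](C)(C)C#CCC/C=C(C)/CC[C@H](C(C)C)CO[Si](C)(C)C(C)(C)C | intermediate
14 | tert-butyl(dimethyl){[(2R,5E)-5-methyl-2-(propan-2-yl)dec-5-en-9-yn-1-yl]oxy}silane | C#CCC/C=C(C)/CC[C@H](C(C)C)CO[Si](C)(C)C(C)(C)C | intermediate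
15 | {(1E,5E,9R)-10-{[tert-butyl(dimethyl)silyl]oxy}-2,6-dimethyl-9-(propan-2-yl)deca-1,5-dien-1-yl}dimethylalumane, formed in the flask | C[Al](C)/C=C(C)/CC/C=C(C)/CC[C@H](C(C)C)CO[Si](C)(C)C(C)(C)C | intermediate
16 | tert-butyl{[(2R,5E,9E)-10-iodo-5,9-dimethyl-2-(propan-2-yl)deca-5,9-dien-1-yl]oxy}dimethylsilane | I/C=C(C)/CC/C=C(C)/CC[C@H](C(C)C)CO[Si](C)(C)C(C)(C)C | intermediate
17 | (2R,5E,9E)-10-iodo-5,9-dimethyl-2-(propan-2-yl)deca-5,9-dien-1-ol | I/C=C(C)/CC/C=C(C)/CC[C@H](C(C)C)CO | intermediate
18 | (2R,5E,9E)-10-iodo-5,9-dimethyl-2-(propan-2-yl)deca-5,9-dienal | I/C=C(C)/CC/C=C(C)/CC[C@H](C(C)C)C=O | intermediate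
19 | dichloro[(1E,5E,9R)-2,6-dimethyl-10-oxo-9-(propan-2-yl)deca-1,5-dien-1-yl]chromium(III), formed in the flask | Cl[Cr](Cl)/C=C(C)/CC/C=C(C)/CC[C@H](C(C)C)C=O | intermediate
20 | (1(10)E,4E,6S,7R)-germacra-1(10),4-dien-6-ol, (1S,2E,6E,10R)-3,7-dimethyl-10-(propan-2-yl)cyclodeca-2,6-dien-1-ol | O[C@H]1[C@@H](C(C)C)CC/C(C)=C/CC/C(C)=C/1 | intermediate
21 | acetic anhydride | CC(=O)OC(C)=O | starting material
22 | (1(10)E,4E,6S,7R)-germacra-1(10),4-dien-6-yl acetate | CC(=O)O[C@H]1[C@@H](C(C)C)CC/C(C)=C/CC/C(C)=C/1 | intermediate
23 | acetoxonium ion: 2-methyl-1,3-dioxan-2-ylium bridging O4 and O6 of the (1R,4R,5S,6S,7R,10R)-1-bromoeudesmane-4,6-diol skeleton, formed in the flask | CC(=[O+]3)O[C@H]1[C@@H](C(C)C)CC[C@@]2(C)[C@H](Br)CC[C@]3(C)[C@H]12 | intermediate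
24 | austradiol acetate, (1R,4R,5S,6S,7R,10R)-1-bromo-4-hydroxyeudesman-6-yl acetate, (1S,2R,4aR,5R,8R,8aS)-5-bromo-8-hydroxy-4a,8-dimethyl-2-(propan-2-yl)decahydronaphthalen-1-yl acetate | CC(=O)O[C@H]1[C@@H](C(C)C)CC[C@@]2(C)[C@H](Br)CC[C@@](C)(O)[C@H]12 | target

**Step count and risks**

Total steps: 13. Longest linear sequence: 13 steps (1 → 24).

Steps most likely to fail:

Step 11. The ring closure may go with poor or reversed facial selectivity at C6. Folding of the ten-membered transition state, with the chromium alkoxide and the isopropyl group both pseudo-equatorial, can override the Felkin–Anh preference and lead to the C6 epimer. The fallback sets out from 18 and comes back at 20. The ring is still closed by the Ni/Cr reaction, but C6 is set afterwards by hydride instead of in the C–C bond formation. The cyclisation mixture, containing the epimer (1R,2E,6E,10R)-3,7-dimethyl-10-(propan-2-yl)cyclodeca-2,6-dien-1-ol F1, would be oxidised as a whole (Dess–Martin periodinane, pyridine, CH2Cl2, 0 °C) to the dienone (2E,6E,10R)-3,7-dimethyl-10-(propan-2-yl)cyclodeca-2,6-dien-1-one F2. F2 would then be reduced with L-Selectride in THF at −78 °C; 1,2-addition is expected for this β,β-disubstituted enone. Hydride should arrive on the ring face away from the C4 and C10 methyl groups, with the isopropyl group pseudo-equatorial, which should give 20. A Corey–Bakshi–Shibata reduction would be the reagent-controlled variant.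

Step 13. The acetoxonium ion may open with acyl transfer to the tertiary oxygen, or the C4 cation may lose a proton instead of being captured. Folding through the other crossed conformer would additionally give the C1/C4/C5/C10 diastereomer, and the fallback does not correct that. The fallback sets out from 20 and comes back at 24. The unprotected dienol would be cyclised with NBS in aqueous acetone at 0 °C, water now serving as the external nucleophile at C4, to give (1R,4R,5S,6S,7R,10R)-1-bromoeudesmane-4,6-diol F3. The secondary C6 hydroxyl of F3 would then be acetylated selectively (Ac2O, pyridine, DMAP, 0 °C), the tertiary C4 hydroxyl being inert under these conditions.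

Step 2. Reduction of the methyl ketone may compete with reduction of the acid, including intramolecular hydride delivery from the acyloxyborane, leading to over-reduction. The fallback sets out from 3 and comes back at 5. Exhaustive reduction with LiAlH4 (THF, 0 °C → rt) would give (2R)-2-(propan-2-yl)hexane-1,5-diol F4 as a mixture of C5 epimers. The primary hydroxyl would be silylated selectively (TBSCl 1.0 equiv, imidazole, CH2Cl2, −20 °C) to (5R)-6-{[tert-butyl(dimethyl)silyl]oxy}-5-(propan-2-yl)hexan-2-ol F5. Dess–Martin oxidation of the secondary alcohol of F5 would then give 5.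

**Further compounds**

F1 | step 11 | (1R,2E,6E,10R)-3,7-dimethyl-10-(propan-2-yl)cyclodeca-2,6-dien-1-ol | O[C@@H]1[C@@H](C(C)C)CC/C(C)=C/CC/C(C)=C/1
F2 | step 11 | (2E,6E,10R)-3,7-dimethyl-10-(propan-2-yl)cyclodeca-2,6-dien-1-one | O=C1[C@@H](C(C)C)CC/C(C)=C/CC/C(C)=C/1
F3 | step 13 | (1R,4R,5S,6S,7R,10R)-1-bromoeudesmane-4,6-diol | O[C@H]1[C@@H](C(C)C)CC[C@@]2(C)[C@H](Br)CC[C@@](C)(O)[C@H]12
F4 | step 2 | (2R)-2-(propan-2-yl)hexane-1,5-diol | CC(O)CC[C@H](C(C)C)CO
F5 | step 2 | (5R)-6-{[tert-butyl(dimethyl)silyl]oxy}-5-(propan-2-yl)hexan-2-ol | CC(O)CC[C@H](C(C)C)CO[Si](C)(C)C(C)(C)C
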